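**Retrosynthetic overview** (carotenoid numbering; ring A = β-ring C1–C6, ring B = ε-ring C1′–C6′)
1. The all-E polyene is cut at C11=C12 (Wittig) into the ring-A C15 phosphonium salt 13 (3-myristate) and the ring-B C25 apo-aldehyde 24 (3′-palmitate); 24 comes from the ring-B C15 salt 21 and C10 dialdehyde 22 (Wittig at C11′=C12′).
2. Ring B is bought intact as (R)-α-ionone (C6′); C3′–O is added by allylic oxidation and C6′-controlled hydride reduction, then palmitoylated; each C13 ketone goes to its C15 salt by vinyl Grignard addition and PPh3·HBr.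
3. Ring A: 13 ← 3-acyloxy-β-ionone 11 ← alkenylstannane 10 ← enyne 9; 9 ← bicyclo[3.1.0]hexane carbinol 7 + myristic acid by cyclopropylcarbinyl-to-homoallyl ring expansion (five- to six-membered).
4. Enabling feature: in ring A the acyloxy carbon C3 is homoallylic to the C5=C6 double bond (C3–C4–C5=C6), and C6 lies between the fully substituted C1 and C5. Ring A is therefore the retron of a C6 cation next to a C3–C4–C5 cyclopropane that can open but cannot eliminate.
5. Ring order: cyclopentenone (bought) → fused cyclopropane (CBS-set carbinol, directed Simmons–Smith; one catalytic stereocentre relayed to C3) → six-membered ring A in the key step; ring B is never built.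

Key step: step 6

Remark: the target is read as (3R,3′R,6′R)-lutein 3-O-tetradecanoate 3′-O-hexadecanoate (myristate on ring A, palmitate on ring B and trans to the polyene), and enantioenriched (R)-α-ionone is taken as a purchasable material.

**Ring A fragment**

Step 1
Reactants: 1 2-methylcyclopent-2-en-1-one
Product: 3 2,5,5-trimethylcyclopent-2-en-1-one, via 2,5-dimethylcyclopent-2-en-1-one 2 (not isolated)
Conditions: LiN(i-Pr)2 (1.05 equiv), THF, −78 °C; MeI; then LiN(i-Pr)2 (1.1 equiv), −78 °C; MeI, DMPU, −78 → 0 °C (one pot)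
Reagents that add atoms: iodomethane, CI
Why: Kinetic α′-deprotonation of the enone at C5 followed by C-methylation, carried out twice, should install the gem-dimethyl group (sequential enolate alkylation), the second enolate forming at the only remaining α′-hydrogen.

Step 2
Reactants: 3 2,5,5-trimethylcyclopent-2-en-1-one
Product: 4 (1R)-2,5,5-trimethylcyclopent-2-en-1-ol
Conditions: Me-CBS oxazaborolidine (15 mol %, enantiomer selected for the (R)-carbinol), catecholborane (1.5 equiv), toluene, −78 °C; aq. NaOH work-up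
Reagents that add atoms: none
Why: Corey–Bakshi–Shibata reduction, with the ketone bound to boron anti to the α-methyl-substituted alkene arm taken as the large group, should deliver hydride to one face, fixed by the catalyst enantiomer, and set the (R)-carbinol, the only stereocentre of ring A made by catalysis.

Step 3
Reactants: 4 (1R)-2,5,5-trimethylcyclopent-2-en-1-ol
Product: 5 (1S,2R,5S)-1,3,3-trimethylbicyclo[3.1.0]hexan-2-ol
Conditions: Et2Zn, CH2I2, CH2Cl2, 0 °C → rt
Reagents that add atoms: diiodomethane, ICI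
Why: Hydroxyl-directed Simmons–Smith cyclopropanation (Furukawa variant) delivers the methylene from the zinc alkoxide to the alkene face syn to oxygen, so both ring-fusion stereocentres (1S,5S) follow from the carbinol by substrate control.

Step 4
Reactants: 5 (1S,2R,5S)-1,3,3-trimethylbicyclo[3.1.0]hexan-2-ol
Product: 6 (1S,5S)-1,3,3-trimethylbicyclo[3.1.0]hexan-2-one
Conditions: Dess–Martin periodinane, pyridine, CH2Cl2, 0 °C → rt
Reagents that add atoms: none
Why: Dess–Martin oxidation of the secondary cyclopropylcarbinol under buffered conditions should give the non-enolisable ketone with the cyclopropane intact, the carbinol stereocentre having done its relay work.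

Step 5
Reactants: 6 (1S,5S)-1,3,3-trimethylbicyclo[3.1.0]hexan-2-one
Product: 7 (1S,5S)-2-ethynyl-1,3,3-trimethylbicyclo[3.1.0]hexan-2-ol (C2 epimers)
Conditions: HC≡CMgBr, THF, 0 °C → rt; aq. NH4Cl
Reagents that add atoms: ethynylmagnesium bromide, C#C[Mg]Br
Why: 1,2-Addition of the small alkynyl Grignard reagent to a ketone without α-hydrogens (no enolisation) should give the tertiary propargylic cyclopropylcarbinol, whose C2 configuration is of no consequence because it is lost in the next step.

Step 6
Reactants: 7 (1S,5S)-2-ethynyl-1,3,3-trimethylbicyclo[3.1.0]hexan-2-ol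
Product: 9 (1R)-4-ethynyl-3,5,5-trimethylcyclohex-3-en-1-yl tetradecanoate, via cyclopropylcarbinyl cation 8 (not isolated)
Conditions: myristic acid (3 equiv), Yb(OTf)3 (10 mol %), 4 Å MS, ClCH2CH2Cl, 40 °C
Reagents that add atoms: tetradecanoic acid (myristic acid), CCCCCCCCCCCCCC(=O)O
Why: Yb(OTf)3 ionises the tertiary propargylic cyclopropylcarbinol 7 to cation 8, whose charge is shared with the cyclopropane; myristic acid then attacks the methine carbon C5 of the bicycle anti to the C1–C5 bond (the zero bridge), which breaks as the C1=C2 double bond forms, so strain release and enyne conjugation drive the change of the cyclopentane into the cyclohexene of ring A. The closest known reaction type is the acid-mediated cyclopropylcarbinyl-to-homoallyl rearrangement with capture by an oxygen nucleophile, as in the conversion of 3,5-cyclosteroid 6-ethers into 3β-esters of 5-ene steroids with carboxylic acids, of sabinene hydrate into terpinen-4-yl derivatives, and of 1-cyclopropylprop-2-yn-1-ols into conjugated enynes by alcohols under lanthanide triflate catalysis. No new ring bond is closed: ring A arises by one-carbon ring expansion, the cyclopropane CH2 ending up between the two former ring-fusion carbons once their shared bond is cut. The new stereocentre (C3 of the carotenoid) is set by substrate control through inversion at the cyclopropane methine, so (5S) in 7 should give (R) in 9. The step needs capture at the secondary methine rather than at the primary cyclopropane CH2, at C2 or at the alkyne terminus: the secondary carbon carries more of the charge, return at C2 is reversible, and since C1 and C3 of the cation are fully substituted there is no β-hydrogen for elimination. The sieves keep water from competing, and any (R)-alcohol formed by water capture would converge on 9 by acylation.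

Step 7
Reactants: 9 (1R)-4-ethynyl-3,5,5-trimethylcyclohex-3-en-1-yl tetradecanoate
Product: 10 (1R)-3,5,5-trimethyl-4-[(E)-2-(tributylstannyl)ethenyl]cyclohex-3-en-1-yl tetradecanoate
Conditions: Bu3SnH (1.05 equiv), PdCl2(PPh3)2 (2 mol %), THF, 0 °C → rt
Reagents that add atoms: tributyltin hydride, CCCC[SnH](CCCC)CCCC
Why: Palladium-catalysed syn-hydrostannation of the terminal alkyne should place tin on the terminal carbon, away from the fully substituted cyclohexenyl group, and give the (E)-alkenylstannane with the ester untouched.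

Step 8
Reactants: 10 (1R)-3,5,5-trimethyl-4-[(E)-2-(tributylstannyl)ethenyl]cyclohex-3-en-1-yl tetradecanoate
Product: 11 (1R)-3,5,5-trimethyl-4-[(1E)-3-oxobut-1-en-1-yl]cyclohex-3-en-1-yl tetradecanoate ((3R)-3-myristoyloxy-β-ionone)
Conditions: AcCl (1.2 equiv), Pd2(dba)3 (2.5 mol %), P(2-furyl)3 (10 mol %), THF, 50 °C
Reagents that add atoms: acetyl chloride, CC(Cl)=O
Why: Stille acylation (zerovalent palladium, acid chloride, alkenylstannane) proceeds with retention of alkene geometry and should give the (E)-enone under neutral conditions that the homoallylic ester tolerates.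

Step 9
Reactants: 11 (3R)-3-myristoyloxy-β-ionone
Product: 12 (1R)-4-[(1E)-3-hydroxy-3-methylpenta-1,4-dien-1-yl]-3,5,5-trimethylcyclohex-3-en-1-yl tetradecanoate (carbinol epimers)
Conditions: CH2=CHMgBr (1.1 equiv), THF, −78 °C; aq. NH4Cl
Reagents that add atoms: vinylmagnesium bromide, C=C[Mg]Br
Why: At −78 °C the vinyl Grignard reagent should add 1,2 to the methyl ketone much faster than to the hindered secondary ester, giving the tertiary bis-allylic alcohol of the vinyl-β-ionol type.

Step 10
Reactants: 12 tertiary bis-allylic alcohol of ring A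
Product: 13 {(2E,4E)-3-methyl-5-[(4R)-2,6,6-trimethyl-4-(tetradecanoyloxy)cyclohex-1-en-1-yl]penta-2,4-dien-1-yl}triphenylphosphonium bromide
Conditions: PPh3·HBr (1.05 equiv), CH2Cl2, 0 °C → rt; crystallisation
Reagents that add atoms: triphenylphosphine hydrobromide, [Br-].c1ccc(cc1)[PH+](c1ccccc1)c1ccccc1
Why: Ionisation of the tertiary allylic alcohol and capture of the dienyl cation by PPh3 at the primary terminus (allylic transposition, the standard entry to C15 Wittig salts) should give mainly the (9E)-salt while the homoallylic ester is not ionised.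

**Ring B fragment**

Step 11
Reactants: 14 (R)-α-ionone
Product: 15 2-methyl-2-{(E)-2-[(1R)-2,6,6-trimethylcyclohex-2-en-1-yl]ethenyl}-1,3-dioxolane
Conditions: HOCH2CH2OH, HC(OEt)3, p-TsOH·H2O (cat.), rt
Reagents that add atoms: ethane-1,2-diol, OCCO
Why: Acid-catalysed ketalisation with orthoformate as water scavenger at room temperature should mask the side-chain enone for the next steps without moving the ring double bond or touching C6.

Step 12
Reactants: 15 (R)-α-ionone ethylene ketal
Product: 16 2-methyl-2-{(E)-2-[(1R)-2,6,6-trimethyl-4-oxocyclohex-2-en-1-yl]ethenyl}-1,3-dioxolane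
Conditions: t-BuOOH, Rh2(cap)4 (1 mol %; cap = caprolactamate), K2CO3, CH2Cl2, rt
Reagents that add atoms: tert-butyl hydroperoxide, CC(C)(C)OO
Why: Dirhodium-catalysed allylic oxidation with t-BuOOH should attack the ring allylic CH2 (C3) and give the enone, the doubly allylic C6–H being tertiary, shielded by the gem-dimethyl group and poorly aligned for abstraction.

Step 13
Reactants: 16 (6R)-3-oxo-α-ionone ethylene ketal
Product: 17 (1R,4R)-3,5,5-trimethyl-4-[(E)-2-(2-methyl-1,3-dioxolan-2-yl)ethenyl]cyclohex-2-en-1-ol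
Conditions: LiBH(s-Bu)3, THF, −78 °C; H2O
Reagents that add atoms: none
Why: 1,2-Reduction of the β,β-disubstituted cyclohexenone by the bulky hydride from the face anti to the pseudo-axial C1 methyl, which is the face of the pseudo-axial C6 side chain, should give the 3,6-trans alcohol (3R) by substrate control from C6.

Step 14
Reactants: 17 (3R,6R)-3-hydroxy-α-ionone ethylene ketal
Product: 18 (1R,4R)-3,5,5-trimethyl-4-[(E)-2-(2-methyl-1,3-dioxolan-2-yl)ethenyl]cyclohex-2-en-1-yl hexadecanoate
Conditions: palmitic acid, DCC, DMAP (cat.), CH2Cl2, rt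
Reagents that add atoms: hexadecanoic acid (palmitic acid), CCCCCCCCCCCCCCCC(=O)O
Why: Steglich esterification acylates the secondary allylic alcohol with retention under neutral conditions that spare the ketal.

Step 15
Reactants: 18 palmitate ketal
Product: 19 (1R,4R)-3,5,5-trimethyl-4-[(1E)-3-oxobut-1-en-1-yl]cyclohex-2-en-1-yl hexadecanoate ((3R,6R)-3-palmitoyloxy-α-ionone)
Conditions: PPTS (cat.), acetone/H2O, rt
Reagents that add atoms: water, O
Why: Mild acid-catalysed hydrolysis of the dioxolane should free the methyl ketone at an acidity that does not ionise the allylic ester or epimerise C6.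

Step 16
Reactants: 19 (3R,6R)-3-palmitoyloxy-α-ionone
Product: 20 (1R,4R)-4-[(1E)-3-hydroxy-3-methylpenta-1,4-dien-1-yl]-3,5,5-trimethylcyclohex-2-en-1-yl hexadecanoate (carbinol epimers)
Conditions: CH2=CHMgBr (1.1 equiv), THF, −78 °C; aq. NH4Cl
Reagents that add atoms: vinylmagnesium bromide, C=C[Mg]Br
Why: As in step 9, low-temperature 1,2-addition to the methyl ketone should outrun attack on the ester and deprotonation at C6.

Step 17
Reactants: 20 tertiary bis-allylic alcohol of ring B
Product: 21 {(2E,4E)-3-methyl-5-[(1R,4R)-4-(hexadecanoyloxy)-2,6,6-trimethylcyclohex-2-en-1-yl]penta-2,4-dien-1-yl}triphenylphosphonium bromide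
Conditions: PPh3·HBr (1.05 equiv), CH2Cl2, 0 °C → rt; crystallisation
Reagents that add atoms: triphenylphosphine hydrobromide, [Br-].c1ccc(cc1)[PH+](c1ccccc1)c1ccccc1
Why: The tertiary dienylic carbinol should ionise far more readily than the secondary allylic ester of the ring, so PPh3 captures the side-chain cation at its primary terminus and gives the C15 salt with both stereocentres intact.

**Assembly**

Step 18
Reactants: 21 ring-B C15 phosphonium bromide; 22 (2E,4E,6E)-2,7-dimethylocta-2,4,6-trienedial (3 equiv)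
Product: 24 (3R,6R)-3-(hexadecanoyloxy)-12′-apo-ε-caroten-12′-al (all-E C25 aldehyde), via phosphonium ylide 23 (not isolated)
Conditions: 21 added slowly to 22 in 1,2-epoxybutane, 60 °C, dark, Ar; then I2 (cat.), CH2Cl2, diffuse light, rt
Reagents that add atoms: none
Why: Wittig olefination under base-free conditions (bromide opens the epoxide and the resulting alkoxide deprotonates the salt) with excess dialdehyde should give the mono-adduct, and iodine-catalysed equilibration should turn any (Z)-isomer at the new bond into the all-E aldehyde.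

Step 19
Reactants: 13 ring-A C15 phosphonium bromide; 24 C25 apo-aldehyde
Product: 26 (3R,3′R,6′R)-β,ε-carotene-3,3′-diyl 3-tetradecanoate 3′-hexadecanoate (CNP0230054.1), via phosphonium ylide 25 (not isolated)
Conditions: 1,2-epoxybutane/CH2Cl2, 60 °C (sealed), dark, Ar; then I2 (cat.), hexane/CH2Cl2, diffuse light, rt
Reagents that add atoms: none
Why: Wittig union of the two halves at C11=C12 under the same ester-tolerant conditions, followed by iodine-catalysed Z-to-E equilibration, should give the all-E polyene with the three stereocentres and both esters untouched.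

**Compound list**
1 | 2-methylcyclopent-2-en-1-one | CC1=CCCC1=O | starting material
2 | 2,5-dimethylcyclopent-2-en-1-one (racemic) | CC1=CCC(C)C1=O | intermediate
3 | 2,5,5-trimethylcyclopent-2-en-1-one | CC1=CCC(C)(C)C1=O | intermediate
4 | (1R)-2,5,5-trimethylcyclopent-2-en-1-ol | O[C@H]1C(C)=CCC1(C)C | intermediate
5 | (1S,2R,5S)-1,3,3-trimethylbicyclo[3.1.0]hexan-2-ol | CC1(C)C[C@@H]2C[C@]2(C)[C@@H]1O | intermediate
6 | (1S,5S)-1,3,3-trimethylbicyclo[3.1.0]hexan-2-one | CC1(C)C[C@@H]2C[C@]2(C)C1=O | intermediate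
7 | (1S,5S)-2-ethynyl-1,3,3-trimethylbicyclo[3.1.0]hexan-2-ol (C2 epimers) | CC1(C)C[C@@H]2C[C@]2(C)C1(O)C#C | intermediate
8 | (1R,5S)-2-ethynyl-1,3,3-trimethylbicyclo[3.1.0]hexan-2-yl cation | CC1(C)C[C@@H]2C[C@]2(C)[C+]1C#C | intermediate
9 | (1R)-4-ethynyl-3,5,5-trimethylcyclohex-3-en-1-yl tetradecanoate | C#CC1=C(C)C[C@@H](OC(=O)CCCCCCCCCCCCC)CC1(C)C | intermediate
10 | (1R)-3,5,5-trimethyl-4-[(E)-2-(tributylstannyl)ethenyl]cyclohex-3-en-1-yl tetradecanoate | CCCC[Sn](CCCC)(CCCC)/C=C/C1=C(C)C[C@@H](OC(=O)CCCCCCCCCCCCC)CC1(C)C | intermediate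
11 | (1R)-3,5,5-trimethyl-4-[(1E)-3-oxobut-1-en-1-yl]cyclohex-3-en-1-yl tetradecanoate | CC(=O)/C=C/C1=C(C)C[C@@H](OC(=O)CCCCCCCCCCCCC)CC1(C)C | intermediate
12 | (1R)-4-[(1E)-3-hydroxy-3-methylpenta-1,4-dien-1-yl]-3,5,5-trimethylcyclohex-3-en-1-yl tetradecanoate (carbinol epimers) | C=CC(C)(O)/C=C/C1=C(C)C[C@@H](OC(=O)CCCCCCCCCCCCC)CC1(C)C | intermediate
13 | {(2E,4E)-3-methyl-5-[(4R)-2,6,6-trimethyl-4-(tetradecanoyloxy)cyclohex-1-en-1-yl]penta-2,4-dien-1-yl}triphenylphosphonium bromide | [Br-].c1ccccc1[P+](c1ccccc1)(c1ccccc1)C/C=C(C)/C=C/C1=C(C)C[C@@H](OC(=O)CCCCCCCCCCCCC)CC1(C)C | intermediate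
14 | (R)-α-ionone, (3E)-4-[(1R)-2,6,6-trimethylcyclohex-2-en-1-yl]but-3-en-2-one | CC(=O)/C=C/[C@H]1C(C)=CCCC1(C)C | starting material
15 | 2-methyl-2-{(E)-2-[(1R)-2,6,6-trimethylcyclohex-2-en-1-yl]ethenyl}-1,3-dioxolane | CC1(/C=C/[C@H]2C(C)=CCCC2(C)C)OCCO1 | intermediate
16 | 2-methyl-2-{(E)-2-[(1R)-2,6,6-trimethyl-4-oxocyclohex-2-en-1-yl]ethenyl}-1,3-dioxolane | O=C1C=C(C)[C@H](/C=C/C2(C)OCCO2)C(C)(C)C1 | intermediate
17 | (1R,4R)-3,5,5-trimethyl-4-[(E)-2-(2-methyl-1,3-dioxolan-2-yl)ethenyl]cyclohex-2-en-1-ol | O[C@H]1C=C(C)[C@H](/C=C/C2(C)OCCO2)C(C)(C)C1 | intermediate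
18 | (1R,4R)-3,5,5-trimethyl-4-[(E)-2-(2-methyl-1,3-dioxolan-2-yl)ethenyl]cyclohex-2-en-1-yl hexadecanoate | CCCCCCCCCCCCCCCC(=O)O[C@H]1C=C(C)[C@H](/C=C/C2(C)OCCO2)C(C)(C)C1 | intermediate
19 | (1R,4R)-3,5,5-trimethyl-4-[(1E)-3-oxobut-1-en-1-yl]cyclohex-2-en-1-yl hexadecanoate | CCCCCCCCCCCCCCCC(=O)O[C@H]1C=C(C)[C@H](/C=C/C(C)=O)C(C)(C)C1 | intermediate
20 | (1R,4R)-4-[(1E)-3-hydroxy-3-methylpenta-1,4-dien-1-yl]-3,5,5-trimethylcyclohex-2-en-1-yl hexadecanoate (carbinol epimers) | CCCCCCCCCCCCCCCC(=O)O[C@H]1C=C(C)[C@H](/C=C/C(C)(O)C=C)C(C)(C)C1 | intermediate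
21 | {(2E,4E)-3-methyl-5-[(1R,4R)-4-(hexadecanoyloxy)-2,6,6-trimethylcyclohex-2-en-1-yl]penta-2,4-dien-1-yl}triphenylphosphonium bromide | CCCCCCCCCCCCCCCC(=O)O[C@H]1C=C(C)[C@H](/C=C/C(C)=C/C[P+](c2ccccc2)(c2ccccc2)c2ccccc2)C(C)(C)C1.[Br-] | intermediate
22 | (2E,4E,6E)-2,7-dimethylocta-2,4,6-trienedial | O=C/C(C)=C/C=C/C=C(C)/C=O | starting material
23 | {(2E,4E)-3-methyl-5-[(1R,4R)-4-(hexadecanoyloxy)-2,6,6-trimethylcyclohex-2-en-1-yl]penta-2,4-dien-1-ylidene}triphenylphosphorane | CCCCCCCCCCCCCCCC(=O)O[C@H]1C=C(C)[C@H](/C=C/C(C)=C/C=P(c2ccccc2)(c2ccccc2)c2ccccc2)C(C)(C)C1 | intermediate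
24 | (3R,6R)-3-(hexadecanoyloxy)-12′-apo-ε-caroten-12′-al (all-E) | CCCCCCCCCCCCCCCC(=O)O[C@H]1C=C(C)[C@H](/C=C/C(C)=C/C=C/C(C)=C/C=C/C=C(C)/C=O)C(C)(C)C1 | intermediate
25 | {(2E,4E)-3-methyl-5-[(4R)-2,6,6-trimethyl-4-(tetradecanoyloxy)cyclohex-1-en-1-yl]penta-2,4-dien-1-ylidene}triphenylphosphorane | c1ccccc1P(c1ccccc1)(c1ccccc1)=C/C=C(C)/C=C/C1=C(C)C[C@@H](OC(=O)CCCCCCCCCCCCC)CC1(C)C | intermediate
26 | (3R,3′R,6′R)-β,ε-carotene-3,3′-diyl 3-tetradecanoate 3′-hexadecanoate (CNP0230054.1) | CCCCCCCCCCCCCCCC(=O)O[C@H]1C=C(C)[C@H](/C=C/C(C)=C/C=C/C(C)=C/C=C/C=C(C)/C=C/C=C(C)/C=C/C2=C(C)C[C@@H](OC(=O)CCCCCCCCCCCCC)CC2(C)C)C(C)(C)C1 | target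

**Totals**
Total step count: 19. Longest linear sequence: 11 steps (steps 1–10, then step 19).

**Steps most likely to fail**

Step 6. The cation may be intercepted by water, by the hydroxyl group of unreacted 7 or at the cyclopropane methylene instead of the methine, or the weakly nucleophilic fatty acid may react so slowly that oligomerisation takes over. The fallback sets out from 7 and separates ring expansion from acylation. Hydrolytic homoallylic ring expansion under the classical equilibrating conditions (HClO4 cat., dioxane/H2O, rt), with water as a small and abundant nucleophile and the same inversion at the methine, should give (1R)-4-ethynyl-3,5,5-trimethylcyclohex-3-en-1-ol F1. Steglich esterification of F1 (myristic acid, DCC, DMAP, CH2Cl2) then returns to the route at 9.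

Step 2. Facial selectivity may be poor, because both α-carbons of the ketone are fully substituted and the catalyst may not tell them apart. The fallback sets out from 3 and replaces catalysis by resolution. Luche reduction (NaBH4, CeCl3·7H2O, MeOH, 0 °C) gives rac-2,5,5-trimethylcyclopent-2-en-1-ol F2. Esterification with (2S)-2-methoxy-2-phenylacetic acid (DCC, DMAP) gives the diastereomers (1R)-2,5,5-trimethylcyclopent-2-en-1-yl (2S)-2-methoxy-2-phenylacetate F3 and (1S)-2,5,5-trimethylcyclopent-2-en-1-yl (2S)-2-methoxy-2-phenylacetate F4, which are separated by chromatography. Saponification of F3 (LiOH, THF/H2O) returns to the route at 4.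

Step 13. Hydride may be delivered to the wrong face of the ring ketone, giving the 3,6-cis alcohol as the main product. The fallback sets out from 16 and corrects the configuration by substitution instead of by face selection. The cis product (1S,4R)-3,5,5-trimethyl-4-[(E)-2-(2-methyl-1,3-dioxolan-2-yl)ethenyl]cyclohex-2-en-1-ol F5 is isolated from the same reduction. Mitsunobu esterification of F5 with palmitic acid (PPh3, DIAD, toluene, 0 °C) inverts C3 and returns to the route at 18, by-passing 17 and step 14.

**Further compounds**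
F1 | step 6 | (1R)-4-ethynyl-3,5,5-trimethylcyclohex-3-en-1-ol | C#CC1=C(C)C[C@@H](O)CC1(C)C
F2 | step 2 | rac-2,5,5-trimethylcyclopent-2-en-1-ol | OC1C(C)=CCC1(C)C
F3 | step 2 | (1R)-2,5,5-trimethylcyclopent-2-en-1-yl (2S)-2-methoxy-2-phenylacetate | CO[C@H](C(=O)O[C@H]1C(C)=CCC1(C)C)c1ccccc1
F4 | step 2 | (1S)-2,5,5-trimethylcyclopent-2-en-1-yl (2S)-2-methoxy-2-phenylacetate | CO[C@H](C(=O)O[C@@H]1C(C)=CCC1(C)C)c1ccccc1
F5 | step 13 | (1S,4R)-3,5,5-trimethyl-4-[(E)-2-(2-methyl-1,3-dioxolan-2-yl)ethenyl]cyclohex-2-en-1-ol | O[C@@H]1C=C(C)[C@H](/C=C/C2(C)OCCO2)C(C)(C)C1
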